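**Retrosynthetic overview**

1. Target ⇐ saponification and desilylation ⇐ diimide saturation of C8′=C9′ ⇐ macrocyclic (R)-dienol 20; the only ring formed in the route is the 14-membered aryl-ether ring (the benzene ring is bought).
2. Key disconnection: the C9′–C10′ bond (the carbinol carbon C10′ and the ring CH2 next to it). C10′ becomes a neopentyl α-aryloxy aldehyde and C9′ the terminal carbon of a (Z)-enyne; one pot (hydroboration, B→Zn exchange, (+)-DAIB-catalysed alkenylzinc addition) closes the ring and sets the only stereocentre from an achiral open chain.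
3. Enabling features: C10′ is flanked by the fully substituted C11′ (gem-dimethyl, O-aryl), so the aldehyde cannot enolise; the 1,2-disubstituted benzene ring and the two in-ring-cis olefins C2′=C3′ and C6′=C7′ (6 of 14 ring atoms sp2) fold the chain; the C8′≡C9′ alkyne is a latent C9′ nucleophile.
4. Open chain 17 ⇐ HWE (C2′=C3′) of arylacetaldehyde 9 (hydroquinone, Claisen allylation, O-alkylation with ethyl 2-bromoisobutyrate) with phosphonate 15 ((Z)-enyne from a cyclopropylcarbinyl–homoallyl rearrangement).

Key step: step 12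

Remark: side-chain carbons are numbered C1′ (benzylic CH2) to C11′ (the OCMe2 carbon), C10′ being the carbinol carbon; Cy2BH for step 12 is prepared beforehand from BH3·SMe2 and cyclohexene; the facial sense of (+)-DAIB is assigned by analogy with its dialkylzinc additions to aldehydes, and the enantiomeric ligand would be used if the opposite sense were found.

**Step 1**
Reactants: 1 hydroquinone (3 equiv)
Product: 2 4-[(triisopropylsilyl)oxy]phenol
Conditions: TIPSCl (1 equiv), imidazole, DMF, 0 °C → rt
Reagents that add atoms: triisopropylsilyl chloride, CC(C)[Si](Cl)(C(C)C)C(C)C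
Why: Statistical mono-silylation (silyl ether formation) of a symmetrical diphenol used in excess; TIPS is chosen because it should survive carbonate, hydride and organozinc reagents and fall to fluoride at the end.

**Step 2**
Reactants: 2 4-[(triisopropylsilyl)oxy]phenol; 3 allyl bromide
Product: 4 1-(allyloxy)-4-[(triisopropylsilyl)oxy]benzene
Conditions: K2CO3, acetone, reflux
Reagents that add atoms: none
Why: Williamson ether synthesis on the one free phenol.

**Step 3**
Reactants: 4 1-(allyloxy)-4-[(triisopropylsilyl)oxy]benzene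
Product: 5 2-allyl-4-[(triisopropylsilyl)oxy]phenol
Conditions: N,N-diethylaniline, 190 °C, sealed, Ar
Reagents that add atoms: none
Why: Aromatic Claisen rearrangement ([3,3]); both ortho positions are equivalent and the para position is blocked, so one regioisomer should form.

**Step 4**
Reactants: 5 2-allyl-4-[(triisopropylsilyl)oxy]phenol; 6 ethyl 2-bromo-2-methylpropanoate
Product: 7 ethyl 2-{2-allyl-4-[(triisopropylsilyl)oxy]phenoxy}-2-methylpropanoate
Conditions: K2CO3, DMF, 70 °C
Reagents that add atoms: none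
Why: O-Alkylation of a phenoxide with a tertiary α-bromo ester (the aryloxyisobutyrate synthesis) builds the tertiary alkyl aryl ether O–C11′.

**Step 5**
Reactants: 7 ethyl 2-{2-allyl-4-[(triisopropylsilyl)oxy]phenoxy}-2-methylpropanoate
Product: 8 2-{2-allyl-4-[(triisopropylsilyl)oxy]phenoxy}-2-methylpropan-1-ol
Conditions: LiAlH4, THF, 0 °C
Reagents that add atoms: none
Why: Hydride reduction of the ester to the neopentyl alcohol (future C10′); the allyl group is a hydride-stable masked aldehyde and the aryl silyl ether is inert at 0 °C.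

**Step 6**
Reactants: 8 2-{2-allyl-4-[(triisopropylsilyl)oxy]phenoxy}-2-methylpropan-1-ol
Product: 9 2-{2-[(1-hydroxy-2-methylpropan-2-yl)oxy]-5-[(triisopropylsilyl)oxy]phenyl}acetaldehyde
Conditions: OsO4 (cat.), NaIO4, 2,6-lutidine, dioxane/H2O, rt; used at once
Reagents that add atoms: osmium tetroxide, O=[Os](=O)(=O)=O; sodium periodate, [Na+].[O-]I(=O)(=O)=O
Why: Lemieux–Johnson oxidative cleavage of the only olefin gives the arylacetaldehyde (C1′–C2′); the lutidine buffer suppresses side reactions of this enolisable aldehyde.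

**Step 7**
Reactants: 10 cyclopropyl methyl ketone; 11 ethynylmagnesium bromide
Product: 12 2-cyclopropylbut-3-yn-2-ol (racemic)
Conditions: THF, 0 °C → rt; aq. NH4Cl
Reagents that add atoms: none
Why: Grignard (acetylide) addition to a ketone; the stereocentre is irrelevant because it is destroyed in step 8.

**Step 8**
Reactants: 12 2-cyclopropylbut-3-yn-2-ol
Product: 13 (Z)-6-bromo-3-methylhex-3-en-1-yne
Conditions: 48% aq. HBr, 0 °C
Reagents that add atoms: hydrogen bromide, Br
Why: Julia olefin synthesis (cyclopropylcarbinyl–homoallyl rearrangement): bromide opens the cyclopropane of the cyclopropylcarbinyl cation, and the slim ethynyl group rather than methyl is expected to sit cis to the new CH2CH2Br chain, giving the Z-enyne (any E isomer would be removed on AgNO3–silica).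

**Step 9**
Reactants: 14 triethyl phosphonoacetate (2 equiv); 13 (Z)-6-bromo-3-methylhex-3-en-1-yne
Product: 15 ethyl (5Z)-2-(diethoxyphosphoryl)-6-methyloct-5-en-7-ynoate (racemic)
Conditions: NaH, DMF, 0 °C; then 13, NaI (cat.), 60 °C
Reagents that add atoms: none
Why: SN2 C-alkylation of the soft, weakly basic sodium phosphonoacetate by a primary bromide (iodide-assisted), which leaves the olefin geometry untouched; excess nucleophile limits dialkylation.

**Step 10**
Reactants: 9 2-{2-[(1-hydroxy-2-methylpropan-2-yl)oxy]-5-[(triisopropylsilyl)oxy]phenyl}acetaldehyde; 15 ethyl (5Z)-2-(diethoxyphosphoryl)-6-methyloct-5-en-7-ynoate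
Product: 16 ethyl (2E,5Z)-2-(2-{2-[(1-hydroxy-2-methylpropan-2-yl)oxy]-5-[(triisopropylsilyl)oxy]phenyl}ethylidene)-6-methyloct-5-en-7-ynoate
Conditions: LiCl, DBU, MeCN, 0 °C → rt
Reagents that add atoms: none
Why: Horner–Wadsworth–Emmons olefination under mild LiCl/amine conditions; the reversible addition and lithium chelation should place CO2Et trans to the CH2Ar group (2E), and the weak base spares the enolisable aldehyde and the terminal alkyne.

**Step 11**
Reactants: 16 ethyl (2E,5Z)-2-(2-{2-[(1-hydroxy-2-methylpropan-2-yl)oxy]-5-[(triisopropylsilyl)oxy]phenyl}ethylidene)-6-methyloct-5-en-7-ynoate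
Product: 17 ethyl (2E,5Z)-6-methyl-2-(2-{2-[(2-methyl-1-oxopropan-2-yl)oxy]-5-[(triisopropylsilyl)oxy]phenyl}ethylidene)oct-5-en-7-ynoate
Conditions: Dess–Martin periodinane, NaHCO3, CH2Cl2, 0 °C → rt
Reagents that add atoms: none
Why: Dess–Martin oxidation of the neopentyl alcohol to the non-enolisable α-aryloxy aldehyde; alkyne, olefins and silyl ether are inert.

**Step 12**
Reactants: 17 ethyl (2E,5Z)-6-methyl-2-(2-{2-[(2-methyl-1-oxopropan-2-yl)oxy]-5-[(triisopropylsilyl)oxy]phenyl}ethylidene)oct-5-en-7-ynoate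
Product: 20 macrocyclic (R)-dienol (C10′ R; 8′E; 6′Z; 2′E), via E-dienylborane 18 (not isolated), via E-dienylzinc 19 (not isolated)
Conditions: Cy2BH (1.1 equiv), toluene/hexane, 0 °C → rt; then syringe-pump addition to Et2Zn (2 equiv), (+)-DAIB (10 mol %), hexane, 0 °C, final c ≈ 0.003 M; aq. NH4Cl
Reagents that add atoms: none
Why: Cy2BH adds syn and anti-Markovnikov to the terminal C8′≡C9′ alkyne only (the neopentyl aldehyde, the ester and the trisubstituted olefins are slower) to give E-dienylborane 18; boron–zinc exchange with Et2Zn gives dienyl(ethyl)zinc 19, whose sp2 carbon C9′ is transferred to the aldehyde carbon C10′ inside the chiral amino-alkoxide–zinc complex of (+)-DAIB. The closest known reaction type is the one-pot hydroboration, boron–zinc exchange and amino-alcohol-catalysed intramolecular alkenylzinc–aldehyde addition that closes large carbocycles and macrolactones from ω-alkynals. The 14-membered ring closes in a 14-exo-trig mode, favoured by slow addition (pseudo-high dilution) and by the ortho-phenylene unit and the two in-ring-cis olefins that bend the chain. The new stereocentre C10′ is catalyst-controlled: in the bimetallic amino-alkoxide transition state (+)-DAIB should deliver the alkenyl group to the Re face of the aldehyde, which gives R, and the new C8′=C9′ bond is E because hydroboration is syn and both metal exchanges retain configuration. The step needs alkenyl rather than ethyl transfer (alkenyl groups leave zinc much faster than ethyl) and addition rather than enolisation (C10′ has no α-hydrogen because C11′ is quaternary).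

**Step 13**
Reactants: 20 macrocyclic (R)-dienol
Product: 21 TIPS ether ethyl ester of the target (C10′ R; 6′Z; 2′E)
Conditions: NBSH (2-nitrobenzenesulfonyl hydrazide), Et3N, CH2Cl2, rt, monitored
Reagents that add atoms: none
Why: Diimide reduction: the concerted syn transfer of H2 is fastest for the 1,2-disubstituted C8′=C9′ olefin of the diene, while the trisubstituted C6′=C7′ and enoate olefins react much more slowly; no metal is involved, so no isomerisation or hydrogenolysis is expected.

**Step 14**
Reactants: 21 TIPS ether ethyl ester of the target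
Product: 23 target, via phenol ethyl ester 22 (not isolated)
Conditions: TBAF, THF, 0 °C; then LiOH, THF/EtOH/H2O, 40 °C, Ar; 1 M HCl to pH 3 at 0 °C
Reagents that add atoms: lithium hydroxide, [Li+].[OH-]
Why: Fluoride desilylation of the aryl silyl ether followed in the same flask by ester saponification; neither stage touches the carbinol stereocentre, the tertiary ether or the olefin geometries.

**Compound list**

1 | hydroquinone | Oc1ccc(O)cc1 | starting material
2 | 4-[(triisopropylsilyl)oxy]phenol | CC(C)[Si](Oc1ccc(O)cc1)(C(C)C)C(C)C | intermediate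
3 | allyl bromide | C=CCBr | starting material
4 | 1-(allyloxy)-4-[(triisopropylsilyl)oxy]benzene | C=CCOc1ccc(O[Si](C(C)C)(C(C)C)C(C)C)cc1 | intermediate
5 | 2-allyl-4-[(triisopropylsilyl)oxy]phenol | C=CCc1cc(O[Si](C(C)C)(C(C)C)C(C)C)ccc1O | intermediate
6 | ethyl 2-bromo-2-methylpropanoate | CCOC(=O)C(C)(C)Br | starting material
7 | ethyl 2-{2-allyl-4-[(triisopropylsilyl)oxy]phenoxy}-2-methylpropanoate | CCOC(=O)C(C)(C)Oc1ccc(O[Si](C(C)C)(C(C)C)C(C)C)cc1CC=C | intermediate
8 | 2-{2-allyl-4-[(triisopropylsilyl)oxy]phenoxy}-2-methylpropan-1-ol | OCC(C)(C)Oc1ccc(O[Si](C(C)C)(C(C)C)C(C)C)cc1CC=C | intermediate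
9 | 2-{2-[(1-hydroxy-2-methylpropan-2-yl)oxy]-5-[(triisopropylsilyl)oxy]phenyl}acetaldehyde | O=CCc1cc(O[Si](C(C)C)(C(C)C)C(C)C)ccc1OC(C)(C)CO | intermediate
10 | cyclopropyl methyl ketone | CC(=O)C1CC1 | starting material
11 | ethynylmagnesium bromide | C#C[Mg]Br | starting material
12 | 2-cyclopropylbut-3-yn-2-ol (racemic) | CC(O)(C#C)C1CC1 | intermediate
13 | (Z)-6-bromo-3-methylhex-3-en-1-yne | C#C/C(C)=C\CCBr | intermediate
14 | triethyl phosphonoacetate | CCOC(=O)CP(=O)(OCC)OCC | starting material
15 | ethyl (5Z)-2-(diethoxyphosphoryl)-6-methyloct-5-en-7-ynoate (racemic) | CCOC(=O)C(CC/C=C(C)\C#C)P(=O)(OCC)OCC | intermediate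
16 | ethyl (2E,5Z)-2-(2-{2-[(1-hydroxy-2-methylpropan-2-yl)oxy]-5-[(triisopropylsilyl)oxy]phenyl}ethylidene)-6-methyloct-5-en-7-ynoate | CCOC(=O)/C(CC/C=C(C)\C#C)=C/Cc1cc(O[Si](C(C)C)(C(C)C)C(C)C)ccc1OC(C)(C)CO | intermediate
17 | ethyl (2E,5Z)-6-methyl-2-(2-{2-[(2-methyl-1-oxopropan-2-yl)oxy]-5-[(triisopropylsilyl)oxy]phenyl}ethylidene)oct-5-en-7-ynoate | CCOC(=O)/C(CC/C=C(C)\C#C)=C/Cc1cc(O[Si](C(C)C)(C(C)C)C(C)C)ccc1OC(C)(C)C=O | intermediate
18 | E-dienyl dicyclohexylborane from 17 (boron on C9′) | CCOC(=O)/C(CC/C=C(C)\C=C\B(C1CCCCC1)C1CCCCC1)=C/Cc1cc(O[Si](C(C)C)(C(C)C)C(C)C)ccc1OC(C)(C)C=O | intermediate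
19 | E-dienyl(ethyl)zinc (zinc on C9′) | CCOC(=O)/C(CC/C=C(C)\C=C\[Zn]CC)=C/Cc1cc(O[Si](C(C)C)(C(C)C)C(C)C)ccc1OC(C)(C)C=O | intermediate
20 | macrocyclic (R)-dienol: 14-membered aryl-ether ring, C10′ R, C8′=C9′ E, C6′=C7′ Z, C2′=C3′ E, ethyl ester, aryl TIPS ether | CC1(C)Oc2ccc(O[Si](C(C)C)(C(C)C)C(C)C)cc2C/C=C(\CC/C=C(C)\C=C\[C@H]1O)C(=O)OCC | intermediate
21 | TIPS ether ethyl ester of the target (C10′ R, C6′=C7′ Z, C2′=C3′ E) | CC1(C)Oc2ccc(O[Si](C(C)C)(C(C)C)C(C)C)cc2C/C=C(\CC/C=C(C)\CC[C@H]1O)C(=O)OCC | intermediate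
22 | ethyl ester of the target (free phenol) | CC1(C)Oc2ccc(O)cc2C/C=C(\CC/C=C(C)\CC[C@H]1O)C(=O)OCC | intermediate
23 | target | CC1(C)Oc2ccc(O)cc2C/C=C(\CC/C=C(C)\CC[C@H]1O)C(=O)O | target

**Step count and risks**

Total steps: 14. Longest linear sequence: 11 steps (steps 1–6 and 10–14); the side chain (steps 7–9) is a three-step branch.

Most likely to fail:

1. Step 12. Intermolecular addition may outrun ring closure (oligomers), ethyl or hydride may be transferred to the hindered aldehyde, and chelation of zinc by the C11′ aryloxy oxygen may erode or reverse facial selectivity. The fallback sets out from 16 and returns at 21. Hydrozirconation of the terminal alkyne of 16 with Cp2Zr(H)Cl followed by iodine should give the (E)-dienyl iodide F1. Dess–Martin oxidation gives the iodo aldehyde F2. A Nozaki–Hiyama–Kishi macrocyclisation (CrCl2, cat. NiCl2, DMSO/THF, high dilution) forms the same C9′–C10′ bond and gives the racemic macrocyclic dienol F3. Diimide (NBSH, Et3N) gives the racemic saturated alcohol F4, and Dess–Martin oxidation gives the macrocyclic ketone F5. Reduction of F5 with (S)-Me-CBS and BH3·SMe2 (large group the tertiary C11′, small group CH2) should give 21.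

2. Step 13. Diimide may over-reduce the C6′=C7′ or C2′=C3′ olefins, or the reaction may stall because diimide disproportionates before conversion is complete. The fallback sets out from 20 and returns at 21. MnO2 oxidation of 20 gives the macrocyclic dienone F6. Copper hydride 1,4-reduction (Stryker's reagent, toluene, rt) saturates only the α,β-bond and gives the ketone F5 of the first fallback. (S)-Me-CBS reduction then re-installs the (R)-carbinol and gives 21.

3. Step 8. The cyclopropylcarbinyl ring opening may show low Z/E selectivity, or bromide may be captured at the alkyne terminus of the propargylic cation (bromoallene). The fallback sets out from 14 and 9 and returns at 16, replacing steps 7–9. Alkylation of 14 with 2-(2-bromoethyl)-1,3-dioxolane (NaH, DMF) gives the acetal phosphonate F7. HWE olefination with 9 (LiCl, DBU) gives the acetal enoate F8, and AcOH/H2O/THF gives the aldehyde F9. Stork–Zhao iodo-olefination with Ph3P=C(I)CH3 (from EtPPh3I, n-BuLi, I2, NaHMDS, −78 °C, one extra equivalent for the free hydroxyl) gives the (Z)-vinyl iodide F10. Sonogashira coupling with trimethylsilylacetylene (Pd(PPh3)2Cl2, CuI, Et3N) proceeds with retention and gives the TMS-enyne F11. K2CO3 in EtOH removes the alkynyl silane and gives 16.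

**Further compounds**

F1 | step 12 | (E)-dienyl iodide alcohol | CCOC(=O)/C(CC/C=C(C)\C=C\I)=C/Cc1cc(O[Si](C(C)C)(C(C)C)C(C)C)ccc1OC(C)(C)CO
F2 | step 12 | (E)-dienyl iodide aldehyde | CCOC(=O)/C(CC/C=C(C)\C=C\I)=C/Cc1cc(O[Si](C(C)C)(C(C)C)C(C)C)ccc1OC(C)(C)C=O
F3 | step 12 | racemic macrocyclic dienol | CC1(C)Oc2ccc(O[Si](C(C)C)(C(C)C)C(C)C)cc2C/C=C(\CC/C=C(C)\C=C\C1O)C(=O)OCC
F4 | step 12 | racemic saturated macrocyclic alcohol | CC1(C)Oc2ccc(O[Si](C(C)C)(C(C)C)C(C)C)cc2C/C=C(\CC/C=C(C)\CCC1O)C(=O)OCC
F5 | step 12 | macrocyclic C10′ ketone | CC1(C)Oc2ccc(O[Si](C(C)C)(C(C)C)C(C)C)cc2C/C=C(\CC/C=C(C)\CCC1=O)C(=O)OCC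
F6 | step 13 | macrocyclic dienone | CC1(C)Oc2ccc(O[Si](C(C)C)(C(C)C)C(C)C)cc2C/C=C(\CC/C=C(C)\C=C\C1=O)C(=O)OCC
F7 | step 8 | ethyl 2-(diethoxyphosphoryl)-4-(1,3-dioxolan-2-yl)butanoate | CCOC(=O)C(CCC1OCCO1)P(=O)(OCC)OCC
F8 | step 8 | acetal enoate | CCOC(=O)/C(CCC1OCCO1)=C/Cc1cc(O[Si](C(C)C)(C(C)C)C(C)C)ccc1OC(C)(C)CO
F9 | step 8 | enoate aldehyde | CCOC(=O)/C(CCC=O)=C/Cc1cc(O[Si](C(C)C)(C(C)C)C(C)C)ccc1OC(C)(C)CO
F10 | step 8 | (Z)-vinyl iodide | CCOC(=O)/C(CC/C=C(C)\I)=C/Cc1cc(O[Si](C(C)C)(C(C)C)C(C)C)ccc1OC(C)(C)CO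
F11 | step 8 | TMS-enyne | CCOC(=O)/C(CC/C=C(C)\C#C[Si](C)(C)C)=C/Cc1cc(O[Si](C(C)C)(C(C)C)C(C)C)ccc1OC(C)(C)CO
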